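**Retrosynthetic overview**

1. The target is an achiral depside with no ring to build: ring A (2,4-dimethoxy-6-propylbenzoyl) is esterified to O4 of ring B, whose C1 carboxylic acid sits between C2–OMe and C6–pentyl. With the pentyl chain removed, C6–H is the only C–H ortho to that acid, because C2 is blocked by OMe; the route rests on this feature.
2. Last disconnection: the C6(ring B)–C1(pentyl) bond, made by carboxylate-directed palladium-catalysed C–H alkylation of the des-pentyl depside acid 10 with pentylboronic acid 11.
3. Acid 10 comes from aldehyde 9 by Pinnick oxidation; the ester C(=O)–O bond of 9 comes from acid chloride 8 and 4-hydroxy-2-methoxybenzaldehyde 7.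
4. Ring A acid 6 comes from 1-bromo-3,5-dimethoxybenzene 1 by Kumada propylation, Vilsmeier–Haack formylation and Pinnick oxidation.
5. Both benzene rings are purchased; no ring is formed at any stage.

Key step: step 6

Remark: carboxylate salts formed in basic media are counted with their free acids, which acidic work-up returns.

**Route**

Step 1
Reactants: 1 1-bromo-3,5-dimethoxybenzene; 2 propylmagnesium bromide
Product: 3 1,3-dimethoxy-5-propylbenzene
Conditions: NiCl2(dppp) (2 mol %), THF, 0 °C to reflux; then aq. NH4Cl
Reagents that add atoms: none
Why: Kumada–Corriu coupling, in which the chelating dppp ligand on nickel enforces fast reductive elimination of the aryl(propyl)nickel intermediate, so β-hydride elimination and propyl isomerisation should stay minor.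

Step 2
Reactants: 3 1,3-dimethoxy-5-propylbenzene
Product: 5 2,4-dimethoxy-6-propylbenzaldehyde, via iminium chloride 4 (not isolated)
Conditions: POCl3 (1.5 equiv), DMF, 0 °C to 70 °C; then H2O, 50 °C
Reagents that add atoms: N,N-dimethylformamide, CN(C)C=O; water, O
Why: Vilsmeier–Haack formylation, in which the chloroiminium electrophile should attack C4 (equivalent to C6) of 3, para to one methoxy group and ortho to the other, in preference to C2 between the two methoxy groups, as is usual for 5-alkylresorcinol dimethyl ethers; water then hydrolyses iminium 4.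

Step 3
Reactants: 5 2,4-dimethoxy-6-propylbenzaldehyde
Product: 6 2,4-dimethoxy-6-propylbenzoic acid
Conditions: NaClO2, NaH2PO4, 2-methyl-2-butene (excess), t-BuOH/H2O, rt
Reagents that add atoms: sodium chlorite, [Na+].[O-]Cl=O
Why: Pinnick oxidation, in which chlorous acid adds to the aldehyde and fragments to the acid while 2-methyl-2-butene traps hypochlorous acid before it can chlorinate the electron-rich ring.

Step 4
Reactants: 6 2,4-dimethoxy-6-propylbenzoic acid; 7 4-hydroxy-2-methoxybenzaldehyde
Product: 9 4-formyl-3-methoxyphenyl 2,4-dimethoxy-6-propylbenzoate, via acid chloride 8 (not isolated)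
Conditions: (COCl)2 (1.3 equiv), DMF (cat.), CH2Cl2, 0 °C to rt, evaporate; then 7, Et3N (1.5 equiv), DMAP (0.1 equiv), CH2Cl2, 0 °C to rt
Reagents that add atoms: none
Why: Acid chloride formation followed by DMAP-catalysed O-acylation of the phenol; the electron-rich, di-ortho-substituted aroyl chloride should react through an acylium-like transition state that tolerates the hindrance, and the formyl group of 7 never meets oxalyl chloride.

Step 5
Reactants: 9 4-formyl-3-methoxyphenyl 2,4-dimethoxy-6-propylbenzoate
Product: 10 4-[(2,4-dimethoxy-6-propylbenzoyl)oxy]-2-methoxybenzoic acid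
Conditions: NaClO2, NaH2PO4, 2-methyl-2-butene (excess), THF/t-BuOH/H2O, 0 °C to rt
Reagents that add atoms: sodium chlorite, [Na+].[O-]Cl=O
Why: Pinnick oxidation in a weakly acidic buffer, which should leave the hindered aryl ester untouched while the scavenger protects both electron-rich rings from chlorination.

Step 6
Reactants: 10 4-[(2,4-dimethoxy-6-propylbenzoyl)oxy]-2-methoxybenzoic acid; 11 pentylboronic acid
Product: 12 4-[(2,4-dimethoxy-6-propylbenzoyl)oxy]-2-methoxy-6-pentylbenzoic acid (target)
Conditions: Pd(OAc)2 (10 mol %), N-acetyl-L-isoleucine (20 mol %), Ag2CO3 (2 equiv), K2HPO4 (1.5 equiv), 1,4-benzoquinone (0.5 equiv), 11 (3 equiv), t-BuOH, 90 °C, sealed tube; then 1 M HCl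
Reagents that add atoms: none
Why: The carboxylate of 10 binds divalent palladium, and a concerted metalation–deprotonation assisted by the N-acetyl amino acid ligand cleaves the C6–H bond of ring B to give a five-membered palladacycle (Pd–O–C(=O)–C1–C6). Transmetalation from pentylboronic acid gives an aryl(pentyl)palladium species, 1,4-benzoquinone promotes C(sp2)–C(sp3) reductive elimination ahead of β-hydride elimination, and Ag2CO3 returns zerovalent palladium to the divalent state. The closest known reaction type is the carboxylate-directed, amino-acid-ligand-accelerated ortho C–H alkylation of benzoic acids with primary alkylboron reagents. No ring is closed and no stereocentre is created. The step needs site selectivity, which the substrate secures: C2 of ring B carries OMe, so C6–H is the only C–H the carboxylate can reach and double alkylation is impossible, while ring A has no free acid and both positions ortho to its carbonyl are substituted. The depside ester carbonyl is flanked by OMe and propyl and should therefore resist the weakly basic tert-butanol medium.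

**Compound list**

1 | 1-bromo-3,5-dimethoxybenzene | COc1cc(Br)cc(OC)c1 | starting material
2 | propylmagnesium bromide | CCC[Mg]Br | starting material
3 | 1,3-dimethoxy-5-propylbenzene | CCCc1cc(OC)cc(OC)c1 | intermediate
4 | (2,4-dimethoxy-6-propylbenzylidene)dimethyliminium chloride (not isolated) | CCCc1cc(OC)cc(OC)c1C=[N+](C)C.[Cl-] | intermediate
5 | 2,4-dimethoxy-6-propylbenzaldehyde | CCCc1cc(OC)cc(OC)c1C=O | intermediate
6 | 2,4-dimethoxy-6-propylbenzoic acid | CCCc1cc(OC)cc(OC)c1C(=O)O | intermediate
7 | 4-hydroxy-2-methoxybenzaldehyde | COc1cc(O)ccc1C=O | starting material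
8 | 2,4-dimethoxy-6-propylbenzoyl chloride (not isolated) | CCCc1cc(OC)cc(OC)c1C(=O)Cl | intermediate
9 | 4-formyl-3-methoxyphenyl 2,4-dimethoxy-6-propylbenzoate | CCCc1cc(OC)cc(OC)c1C(=O)Oc1ccc(C=O)c(OC)c1 | intermediate
10 | 4-[(2,4-dimethoxy-6-propylbenzoyl)oxy]-2-methoxybenzoic acid | CCCc1cc(OC)cc(OC)c1C(=O)Oc1ccc(C(=O)O)c(OC)c1 | intermediate
11 | pentylboronic acid | CCCCCB(O)O | starting material
12 | 4-[(2,4-dimethoxy-6-propylbenzoyl)oxy]-2-methoxy-6-pentylbenzoic acid (CNP0590692.0) | CCCCCc1cc(OC(=O)c2c(CCC)cc(OC)cc2OC)cc(OC)c1C(=O)O | target

**Step count**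

Total steps: 6. Longest linear sequence: 6 steps (1 → 3 → 5 → 6 → 9 → 10 → 12).

**Steps most likely to fail**

Step 6 (C–H pentylation). β-Hydride elimination from the pentylpalladium intermediate, protodeboronation or homocoupling of the boronic acid, silver-promoted protodecarboxylation of the di-ortho-substituted product, or transesterification of the depside ester could each erode the outcome. The fallback abandons C–H functionalisation and installs the pentyl chain with ring B from the start. It sets out from acid chloride 8 (made from 6 as in step 4) and returns at target 12.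
- Olivetol F1 (5-pentylbenzene-1,3-diol, purchased) would be formylated under Vilsmeier–Haack conditions (POCl3, DMF, then water) through iminium chloride F2 to 2,4-dihydroxy-6-pentylbenzaldehyde F3.
- The C4 hydroxyl of this aldehyde, which is not hydrogen-bonded to the formyl group, would be acylated selectively by 8 (Et3N, CH2Cl2, 0 °C) to give 4-formyl-3-hydroxy-5-pentylphenyl 2,4-dimethoxy-6-propylbenzoate F4.
- The chelated hydroxyl that remains would be methylated (MeI, K2CO3, DMF, rt) to give 4-formyl-3-methoxy-5-pentylphenyl 2,4-dimethoxy-6-propylbenzoate F5.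
- Pinnick oxidation under the conditions of step 5 would then give 12.

Step 4 (ester formation). Acylation of the weakly nucleophilic para-formyl phenol by the di-ortho-substituted acid chloride may be slow, so that hydrolysis of the acid chloride on work-up returns acid 6. The fallback changes the phenol partner, the mode of activation and the way the acid is unveiled. It sets out from acid 6 and returns at 10, bypassing 9 and step 5.
- 4-Hydroxy-2-methoxybenzoic acid F6 (purchased) would be esterified selectively at the carboxylate (BnBr, KHCO3, DMF) to benzyl 4-hydroxy-2-methoxybenzoate F7.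
- Acid 6 would be activated with trifluoroacetic anhydride in toluene as mixed anhydride F8, which should acylate the phenol through an acylium-type pathway to give benzyl 4-[(2,4-dimethoxy-6-propylbenzoyl)oxy]-2-methoxybenzoate F9.
- Hydrogenolysis (H2, palladium on carbon, EtOAc) would then release 10.

Step 1 (Kumada propylation). β-Hydride elimination at the propylnickel stage would cause hydrodebromination, and Grignard homocoupling or isomerisation to an isopropyl group could also lower the quality of 3. The fallback replaces the sp2–sp3 coupling by an sp2–sp2 coupling followed by reduction. It sets out from 1 and returns at 3.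
- Suzuki–Miyaura coupling of 1 with (E)-prop-1-en-1-ylboronic acid F10 (purchased) using Pd(dppf)Cl2 and K2CO3 in dioxane/H2O at 80 °C should give (E)-1,3-dimethoxy-5-(prop-1-en-1-yl)benzene F11.
- Hydrogenation (H2, palladium on carbon, EtOAc) would then give 3.

**Further compounds**

F1 | step 6 | olivetol (5-pentylbenzene-1,3-diol, purchased input) | CCCCCc1cc(O)cc(O)c1
F2 | step 6 | (2,4-dihydroxy-6-pentylbenzylidene)dimethyliminium chloride (not isolated) | CCCCCc1cc(O)cc(O)c1C=[N+](C)C.[Cl-]
F3 | step 6 | 2,4-dihydroxy-6-pentylbenzaldehyde | CCCCCc1cc(O)cc(O)c1C=O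
F4 | step 6 | 4-formyl-3-hydroxy-5-pentylphenyl 2,4-dimethoxy-6-propylbenzoate | CCCCCc1cc(OC(=O)c2c(CCC)cc(OC)cc2OC)cc(O)c1C=O
F5 | step 6 | 4-formyl-3-methoxy-5-pentylphenyl 2,4-dimethoxy-6-propylbenzoate | CCCCCc1cc(OC(=O)c2c(CCC)cc(OC)cc2OC)cc(OC)c1C=O
F6 | step 4 | 4-hydroxy-2-methoxybenzoic acid (purchased input) | COc1cc(O)ccc1C(=O)O
F7 | step 4 | benzyl 4-hydroxy-2-methoxybenzoate | COc1cc(O)ccc1C(=O)OCc1ccccc1
F8 | step 4 | 2,4-dimethoxy-6-propylbenzoic trifluoroacetic anhydride (not isolated) | CCCc1cc(OC)cc(OC)c1C(=O)OC(=O)C(F)(F)F
F9 | step 4 | benzyl 4-[(2,4-dimethoxy-6-propylbenzoyl)oxy]-2-methoxybenzoate | CCCc1cc(OC)cc(OC)c1C(=O)Oc1ccc(C(=O)OCc2ccccc2)c(OC)c1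
F10 | step 1 | (E)-prop-1-en-1-ylboronic acid (purchased input) | C/C=C/B(O)O
F11 | step 1 | (E)-1,3-dimethoxy-5-(prop-1-en-1-yl)benzene | C/C=C/c1cc(OC)cc(OC)c1
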